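## Plan

1. Numbering (eudesmane): ring A = C1–C5 + C10, ring B = C5–C10, C14 on C10, C15 on C4, propenoate C11(=C13)–C12 on C7. Retrosynthesis: remove the C8 acetyl and the silyl groups; cut C7–C8, C5–C10 and the C4–O bond in one step back to an acyclic (E,E)-epoxy aldehyde; then cut C11–C13 (Negishi), C6–C7 (alkynylation) and C8–C9 (Wittig) back to geranyl acetate.
2. Forward: geranyl acetate → C8-homologated hydroxy enal → alkynylation (sets C6) → silanol tether, iodoalkene, epoxide, allylboronate, aldehyde → one-flask closure of ring A (C5–C10), a temporary O4–Si–O6 ring and ring B (C7–C8) → acetylation → desilylation.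
3. Feature used: C7 carries the propenoate and lies between the C6 and C8 carbinols, so C7–C8 is the bond a 2-(methoxycarbonyl)allyl boronate makes with a C8 aldehyde. C10 (quaternary, methyl) lies next to the C1 carbinol and C5 next to the tertiary C4 carbinol, so C5–C10 is the bond an E-C4=C5 olefin makes with a C1–C10 epoxide. O6 stands 1,3 to O4 across C5, so a silanol on O6 can deliver O4.
4. Stereochemistry: C6 from the ligand-controlled alkynylation; C1 and C10 from the Shi epoxide (C10 inverted); C5 and C4 from anti addition across the E-olefin in a chair; C7 and C8 from the chair allylboration with the Z-configured ester.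

Key step: step 13

Assumption: α/β refer to the usual eudesmane drawing (10-methyl β). The ProPhenol antipode used in step 6 is the one that gives the (4R)-carbinol; its sense is not fixed here and would be checked on the first run (Mosher ester).

## Route

Step 1
Reactants: 1 geranyl acetate
Product: 3 (2E,6E)-3,7-dimethyl-8-oxoocta-2,6-dien-1-yl acetate, via 8-hydroxygeranyl acetate 2 (not isolated)
Conditions: SeO2 (cat.), t-BuOOH, salicylic acid (cat.), CH2Cl2, rt; then MnO2, CH2Cl2, rt
Reagents that add atoms: tert-butyl hydroperoxide, CC(C)(C)OO; selenium dioxide (catalytic oxygen carrier), O=[Se]=O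
Why: Allylic oxidation (SeO2/t-BuOOH, ene then [2,3] shift) should attack the E-methyl of the terminal trisubstituted olefin, the acetate-bearing olefin being deactivated, and MnO2 then oxidises only the new allylic alcohol.

Step 2
Reactants: 3 (2E,6E)-3,7-dimethyl-8-oxoocta-2,6-dien-1-yl acetate
Product: 4 (2E,6E)-3,7-dimethylnona-2,6,8-trien-1-yl acetate
Conditions: Ph3PCH3Br, KHMDS, THF, −78 to 0 °C
Reagents that add atoms: methyltriphenylphosphonium bromide, C[P+](c1ccccc1)(c1ccccc1)c1ccccc1.[Br-]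
Why: Wittig methylenation of the enal; the non-stabilised ylide should react with the aldehyde far faster than with the acetate at low temperature.

Step 3
Reactants: 4 (2E,6E)-3,7-dimethylnona-2,6,8-trien-1-yl acetate
Product: 6 (2E,6E)-3,7-dimethylnona-2,6-diene-1,9-diol, via B-alkyl-9-BBN adduct 5 (not isolated)
Conditions: 9-BBN, THF, 0 °C to rt; then NaOH, H2O2, H2O/MeOH, 0 °C to rt
Reagents that add atoms: 9-borabicyclo[3.3.1]nonane (boron held only in 5), B1C2CCCC1CCC2; hydrogen peroxide, OO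
Why: Hydroboration–oxidation with the bulky 9-BBN should be selective for the monosubstituted terminal olefin (boron on C8), and the alkaline peroxide work-up also saponifies the allylic acetate.

Step 4
Reactants: 6 (2E,6E)-3,7-dimethylnona-2,6-diene-1,9-diol
Product: 7 (2E,6E)-9-hydroxy-3,7-dimethylnona-2,6-dienal
Conditions: MnO2, CH2Cl2, rt
Reagents that add atoms: none
Why: MnO2 oxidises only the allylic primary alcohol, leaves the homoallylic one and keeps the E geometry.

Step 5
Reactants: 7 (2E,6E)-9-hydroxy-3,7-dimethylnona-2,6-dienal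
Product: 8 (2E,6E)-3,7-dimethyl-9-(triethylsilyloxy)nona-2,6-dienal
Conditions: TESCl, imidazole, CH2Cl2, 0 °C
Reagents that add atoms: chlorotriethylsilane, CC[Si](Cl)(CC)CC
Why: Standard silylation of the remaining primary alcohol, which the aldehyde tolerates.

Step 6
Reactants: 8 (2E,6E)-3,7-dimethyl-9-(triethylsilyloxy)nona-2,6-dienal; 9 methyl propiolate
Product: 10 methyl (4R,5E,9E)-4-hydroxy-6,10-dimethyl-12-(triethylsilyloxy)dodeca-5,9-dien-2-ynoate
Conditions: Me2Zn, ProPhenol (20 mol%), Ph3PO (cat.), toluene, 4 °C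
Reagents that add atoms: none
Why: Zn–ProPhenol-catalysed asymmetric alkynylation of an α,β-unsaturated aldehyde; the ligand antipode that delivers the zinc alkynylide to the Si face of the formyl group sets the C6 carbinol as R.

Step 7
Reactants: 10 methyl (4R,5E,9E)-4-hydroxy-6,10-dimethyl-12-(triethylsilyloxy)dodeca-5,9-dien-2-ynoate
Product: 12 methyl (4R,5E,9E)-4-[(di-tert-butylhydroxysilyl)oxy]-6,10-dimethyl-12-(triethylsilyloxy)dodeca-5,9-dien-2-ynoate, via silyl triflate 11 (not isolated)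
Conditions: t-Bu2Si(OTf)2, 2,6-lutidine, CH2Cl2, −78 to 0 °C; then aq. NaHCO3
Reagents that add atoms: di-tert-butylsilyl bis(trifluoromethanesulfonate), CC(C)(C)[Si](OS(=O)(=O)C(F)(F)F)(OS(=O)(=O)C(F)(F)F)C(C)(C)C; water, O
Why: Monosilylation of the secondary alcohol with the hindered bis-triflate and hydrolysis of the remaining Si–OTf should give the tethered di-tert-butylsilanol; no stereocentre is touched and the epoxide is not yet present.

Step 8
Reactants: 12 methyl (4R,5E,9E)-4-[(di-tert-butylhydroxysilyl)oxy]-6,10-dimethyl-12-(triethylsilyloxy)dodeca-5,9-dien-2-ynoate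
Product: 14 methyl (2E,4R,5E,9E)-4-[(di-tert-butylhydroxysilyl)oxy]-2-iodo-6,10-dimethyl-12-(triethylsilyloxy)dodeca-2,5,9-trienoate, via α-stannyl enoate 13 (not isolated)
Conditions: Bu3SnH, Pd(PPh3)4 (cat.), THF, 0 °C; then I2, CH2Cl2, 0 °C
Reagents that add atoms: tributyltin hydride (tin held only in 13), CCCC[SnH](CCCC)CCCC; iodine, II
Why: Palladium-catalysed syn hydrostannation of the ynoate places tin α to the ester and away from the branched C6, and iododestannylation with retention gives the alkenyl iodide with C6 cis to the ester.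

Step 9
Reactants: 14 methyl (2E,4R,5E,9E)-4-[(di-tert-butylhydroxysilyl)oxy]-2-iodo-6,10-dimethyl-12-(triethylsilyloxy)dodeca-2,5,9-trienoate
Product: 15 methyl (2E,4R,5E)-4-[(di-tert-butylhydroxysilyl)oxy]-2-iodo-6-methyl-8-{(2R,3R)-3-methyl-3-[2-(triethylsilyloxy)ethyl]oxiran-2-yl}octa-2,5-dienoate
Conditions: Shi ketone (D-fructose-derived, 30 mol%), Oxone, K2CO3, Bu4NHSO4, MeCN/DMM, aq. borate buffer, 0 °C
Reagents that add atoms: potassium peroxymonosulfate (Oxone), [K+].[O-]S(=O)(=O)OO
Why: Shi epoxidation should take the electron-rich, unhindered C1=C10 olefin (the other two are deactivated by the allylic oxygen or by conjugation) and give the (R,R)-epoxide through the spiro transition state.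

Step 10
Reactants: 15 methyl (2E,4R,5E)-4-[(di-tert-butylhydroxysilyl)oxy]-2-iodo-6-methyl-8-{(2R,3R)-3-methyl-3-[2-(triethylsilyloxy)ethyl]oxiran-2-yl}octa-2,5-dienoate; 16 2-(iodomethyl)-4,4,5,5-tetramethyl-1,3,2-dioxaborolane
Product: 18 methyl (2Z,4R,5E)-4-[(di-tert-butylhydroxysilyl)oxy]-6-methyl-8-{(2R,3R)-3-methyl-3-[2-(triethylsilyloxy)ethyl]oxiran-2-yl}-2-[(pinacolatoboryl)methyl]octa-2,5-dienoate, via borylmethylzinc iodide 17 (not isolated)
Conditions: 16, Zn dust, THF, rt; then 15, Pd(PPh3)4 (cat.), THF, rt to 40 °C (excess 17 to allow for the silanol proton)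
Reagents that add atoms: zinc (held only in 17), [Zn]
Why: Negishi coupling of the alkenyl iodide with the α-boryl alkylzinc reagent proceeds with retention of olefin geometry and should tolerate epoxide, ester and silyl ethers.

Step 11
Reactants: 18 methyl (2Z,4R,5E)-4-[(di-tert-butylhydroxysilyl)oxy]-6-methyl-8-{(2R,3R)-3-methyl-3-[2-(triethylsilyloxy)ethyl]oxiran-2-yl}-2-[(pinacolatoboryl)methyl]octa-2,5-dienoate
Product: 19 methyl (2Z,4R,5E)-4-[(di-tert-butylhydroxysilyl)oxy]-8-[(2R,3R)-3-(2-hydroxyethyl)-3-methyloxiran-2-yl]-6-methyl-2-[(pinacolatoboryl)methyl]octa-2,5-dienoate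
Conditions: PPTS, MeOH/CH2Cl2, 0 °C
Reagents that add atoms: none
Why: Mild acid methanolysis cleaves the primary triethylsilyl ether selectively; the hindered silanol, the pinacol boronate and the epoxide should survive the short exposure.

Step 12
Reactants: 19 methyl (2Z,4R,5E)-4-[(di-tert-butylhydroxysilyl)oxy]-8-[(2R,3R)-3-(2-hydroxyethyl)-3-methyloxiran-2-yl]-6-methyl-2-[(pinacolatoboryl)methyl]octa-2,5-dienoate
Product: 20 methyl (2Z,4R,5E)-4-[(di-tert-butylhydroxysilyl)oxy]-6-methyl-8-[(2R,3R)-3-methyl-3-(2-oxoethyl)oxiran-2-yl]-2-[(pinacolatoboryl)methyl]octa-2,5-dienoate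
Conditions: Dess–Martin periodinane, NaHCO3, CH2Cl2, 0 °C; crude used at once
Reagents that add atoms: none
Why: Buffered Dess–Martin oxidation is non-basic and should avoid β-elimination of the β,γ-epoxy aldehyde, which is not stored.

Step 13
Reactants: 20 methyl (2Z,4R,5E)-4-[(di-tert-butylhydroxysilyl)oxy]-6-methyl-8-[(2R,3R)-3-methyl-3-(2-oxoethyl)oxiran-2-yl]-2-[(pinacolatoboryl)methyl]octa-2,5-dienoate
Product: 23 methyl 1β-(tert-butyldimethylsilyloxy)-4α,6α-(di-tert-butylsilylenedioxy)-8α-hydroxyeudesm-11(13)-en-12-oate, via monocyclic aldehyde 21 (not isolated), via O8-pinacolborate 22 (not isolated)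
Conditions: TBSOTf (1.1 eq), 2,6-di-tert-butyl-4-methylpyridine, CH2Cl2, −78 °C; then 25–40 °C; aq. NaHCO3
Reagents that add atoms: tert-butyldimethylsilyl trifluoromethanesulfonate, CC(C)(C)[Si](C)(C)OS(=O)(=O)C(F)(F)F
Why: Proposed new method: TBSOTf silylates the oxirane oxygen, the E-C4=C5 olefin opens the epoxide at tertiary C10 with inversion (C5–C10, ring A, 6-endo at the olefin), the tertiary C4 cation is captured anti by the tethered silanol oxygen (temporary 1,3,2-dioxasilinane, six-membered, trans-fused), and on warming C7 of the allylboronate adds to the C8 aldehyde, now six atoms away, through a closed chair transition state (C7–C8, ring B, six-membered). The closest known reaction types are silyl-triflate/hindered-pyridine epoxide-initiated cation–olefin cyclisations of epoxygeranyl-type substrates, capture of onium intermediates by tethered di-tert-butylsilanols, and type I carbonyl allylboration with 2-alkoxycarbonylallyl boronates; their merger in one flask is what is new. C1 keeps the epoxide configuration and C10 is set by backside attack on the E-epoxide (C9 equatorial, methyl axial); C5 and C4 follow from anti addition across the E-olefin in a chair (H5 axial, O4 equatorial); C7 and C8 follow from the chair–chair allylboration, in which the Z-ester geometry places C6 trans to CH2B and so gives the anti, diequatorial pair. The step needs cyclisation to outrun elimination of the silyloxonium ion and proton loss from C4, which the non-nucleophilic base, the low temperature and the six-membered silanol tether (matched C6 configuration, C7 equatorial) should secure. It also needs the allylboration to wait for ring A, which the ten-membered alternative before cyclisation and the uncatalysed boronate should ensure; O1 emerges as its TBS ether and O8 as a borate, so the two new hydroxyls are differentiated.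

Step 14
Reactants: 23 methyl 1β-(tert-butyldimethylsilyloxy)-4α,6α-(di-tert-butylsilylenedioxy)-8α-hydroxyeudesm-11(13)-en-12-oate
Product: 24 methyl 8α-acetoxy-1β-(tert-butyldimethylsilyloxy)-4α,6α-(di-tert-butylsilylenedioxy)eudesm-11(13)-en-12-oate
Conditions: Ac2O, DMAP, pyridine, CH2Cl2, rt
Reagents that add atoms: acetic anhydride, CC(=O)OC(C)=O
Why: DMAP-catalysed acetylation of the only free hydroxyl, the equatorial C8 alcohol.

Step 15
Reactants: 24 methyl 8α-acetoxy-1β-(tert-butyldimethylsilyloxy)-4α,6α-(di-tert-butylsilylenedioxy)eudesm-11(13)-en-12-oate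
Product: 25 methyl 8α-acetoxy-1β,4α,6α-trihydroxyeudesm-11(13)-en-12-oate (CNP0272656.1)
Conditions: HF·pyridine, pyridine, THF, 0 °C to rt
Reagents that add atoms: none
Why: Buffered fluoride cleaves the silylene and the TBS ether under non-basic conditions that should spare the acetate and the acrylate and avoid lactonisation of the freed 6-hydroxyl onto the ester.

## Compound list

1 | geranyl acetate | CC(=O)OC/C=C(\C)CCC=C(C)C | starting material
2 | (2E,6E)-8-hydroxy-3,7-dimethylocta-2,6-dien-1-yl acetate | CC(=O)OC/C=C(\C)CC/C=C(\C)CO | intermediate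
3 | (2E,6E)-3,7-dimethyl-8-oxoocta-2,6-dien-1-yl acetate | CC(=O)OC/C=C(\C)CC/C=C(\C)C=O | intermediate
4 | (2E,6E)-3,7-dimethylnona-2,6,8-trien-1-yl acetate | CC(=O)OC/C=C(\C)CC/C=C(\C)C=C | intermediate
5 | (2E,6E)-9-(9-borabicyclo[3.3.1]nonan-9-yl)-3,7-dimethylnona-2,6-dien-1-yl acetate | CC(=O)OC/C=C(\C)CC/C=C(\C)CCB1C2CCCC1CCC2 | intermediate
6 | (2E,6E)-3,7-dimethylnona-2,6-diene-1,9-diol | OC/C=C(\C)CC/C=C(\C)CCO | intermediate
7 | (2E,6E)-9-hydroxy-3,7-dimethylnona-2,6-dienal | O=C/C=C(\C)CC/C=C(\C)CCO | intermediate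
8 | (2E,6E)-3,7-dimethyl-9-(triethylsilyloxy)nona-2,6-dienal | O=C/C=C(\C)CC/C=C(\C)CCO[Si](CC)(CC)CC | intermediate
9 | methyl propiolate | C#CC(=O)OC | starting material
10 | methyl (4R,5E,9E)-4-hydroxy-6,10-dimethyl-12-(triethylsilyloxy)dodeca-5,9-dien-2-ynoate | COC(=O)C#C[C@H](O)/C=C(\C)CC/C=C(\C)CCO[Si](CC)(CC)CC | intermediate
11 | methyl (4R,5E,9E)-4-{[di-tert-butyl(trifluoromethanesulfonyloxy)silyl]oxy}-6,10-dimethyl-12-(triethylsilyloxy)dodeca-5,9-dien-2-ynoate | COC(=O)C#C[C@H](O[Si](OS(=O)(=O)C(F)(F)F)(C(C)(C)C)C(C)(C)C)/C=C(\C)CC/C=C(\C)CCO[Si](CC)(CC)CC | intermediate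
12 | methyl (4R,5E,9E)-4-[(di-tert-butylhydroxysilyl)oxy]-6,10-dimethyl-12-(triethylsilyloxy)dodeca-5,9-dien-2-ynoate | COC(=O)C#C[C@H](O[Si](O)(C(C)(C)C)C(C)(C)C)/C=C(\C)CC/C=C(\C)CCO[Si](CC)(CC)CC | intermediate
13 | methyl (2E,4R,5E,9E)-4-[(di-tert-butylhydroxysilyl)oxy]-6,10-dimethyl-2-(tributylstannyl)-12-(triethylsilyloxy)dodeca-2,5,9-trienoate | COC(=O)/C([Sn](CCCC)(CCCC)CCCC)=C\[C@H](O[Si](O)(C(C)(C)C)C(C)(C)C)/C=C(\C)CC/C=C(\C)CCO[Si](CC)(CC)CC | intermediate
14 | methyl (2E,4R,5E,9E)-4-[(di-tert-butylhydroxysilyl)oxy]-2-iodo-6,10-dimethyl-12-(triethylsilyloxy)dodeca-2,5,9-trienoate | COC(=O)/C(I)=C\[C@H](O[Si](O)(C(C)(C)C)C(C)(C)C)/C=C(\C)CC/C=C(\C)CCO[Si](CC)(CC)CC | intermediate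
15 | methyl (2E,4R,5E)-4-[(di-tert-butylhydroxysilyl)oxy]-2-iodo-6-methyl-8-{(2R,3R)-3-methyl-3-[2-(triethylsilyloxy)ethyl]oxiran-2-yl}octa-2,5-dienoate | COC(=O)/C(I)=C\[C@H](O[Si](O)(C(C)(C)C)C(C)(C)C)/C=C(\C)CC[C@H]1O[C@]1(C)CCO[Si](CC)(CC)CC | intermediate
16 | 2-(iodomethyl)-4,4,5,5-tetramethyl-1,3,2-dioxaborolane | ICB1OC(C)(C)C(C)(C)O1 | starting material
17 | [(4,4,5,5-tetramethyl-1,3,2-dioxaborolan-2-yl)methyl]zinc iodide | I[Zn]CB1OC(C)(C)C(C)(C)O1 | intermediate
18 | methyl (2Z,4R,5E)-4-[(di-tert-butylhydroxysilyl)oxy]-6-methyl-8-{(2R,3R)-3-methyl-3-[2-(triethylsilyloxy)ethyl]oxiran-2-yl}-2-[(pinacolatoboryl)methyl]octa-2,5-dienoate | COC(=O)/C(CB1OC(C)(C)C(C)(C)O1)=C\[C@H](O[Si](O)(C(C)(C)C)C(C)(C)C)/C=C(\C)CC[C@H]1O[C@]1(C)CCO[Si](CC)(CC)CC | intermediate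
19 | methyl (2Z,4R,5E)-4-[(di-tert-butylhydroxysilyl)oxy]-8-[(2R,3R)-3-(2-hydroxyethyl)-3-methyloxiran-2-yl]-6-methyl-2-[(pinacolatoboryl)methyl]octa-2,5-dienoate | COC(=O)/C(CB1OC(C)(C)C(C)(C)O1)=C\[C@H](O[Si](O)(C(C)(C)C)C(C)(C)C)/C=C(\C)CC[C@H]1O[C@]1(C)CCO | intermediate
20 | methyl (2Z,4R,5E)-4-[(di-tert-butylhydroxysilyl)oxy]-6-methyl-8-[(2R,3R)-3-methyl-3-(2-oxoethyl)oxiran-2-yl]-2-[(pinacolatoboryl)methyl]octa-2,5-dienoate | COC(=O)/C(CB1OC(C)(C)C(C)(C)O1)=C\[C@H](O[Si](O)(C(C)(C)C)C(C)(C)C)/C=C(\C)CC[C@H]1O[C@]1(C)CC=O | intermediate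
21 | monocyclic aldehyde: ring A closed; 1β-OTBS; 10β-methyl and 10-CH2CHO; 5αH; 4β-methyl; O4 and O6 bridged by di-tert-butylsilylene (1,3,2-dioxasilinane); C6 bearing the (Z)-2-(methoxycarbonyl)-3-(pinacolatoboryl)prop-1-enyl group | O=CC[C@@]1(C)[C@H](O[Si](C)(C)C(C)(C)C)CC[C@@]2(C)O[Si](C(C)(C)C)(C(C)(C)C)O[C@@H](/C=C(\C(=O)OC)CB3OC(C)(C)C(C)(C)O3)[C@H]12 | intermediate
22 | methyl 1β-(tert-butyldimethylsilyloxy)-4α,6α-(di-tert-butylsilylenedioxy)-8α-[(pinacolatoboryl)oxy]eudesm-11(13)-en-12-oate | C=C(C(=O)OC)[C@H]1[C@H](O3)[C@@H]2[C@@](C)(C[C@@H]1OB4OC(C)(C)C(C)(C)O4)[C@H](O[Si](C)(C)C(C)(C)C)CC[C@@]2(C)O[Si]3(C(C)(C)C)C(C)(C)C | intermediate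
23 | methyl 1β-(tert-butyldimethylsilyloxy)-4α,6α-(di-tert-butylsilylenedioxy)-8α-hydroxyeudesm-11(13)-en-12-oate | C=C(C(=O)OC)[C@H]1[C@H](O3)[C@@H]2[C@@](C)(C[C@@H]1O)[C@H](O[Si](C)(C)C(C)(C)C)CC[C@@]2(C)O[Si]3(C(C)(C)C)C(C)(C)C | intermediate
24 | methyl 8α-acetoxy-1β-(tert-butyldimethylsilyloxy)-4α,6α-(di-tert-butylsilylenedioxy)eudesm-11(13)-en-12-oate | C=C(C(=O)OC)[C@H]1[C@H](O3)[C@@H]2[C@@](C)(C[C@@H]1OC(C)=O)[C@H](O[Si](C)(C)C(C)(C)C)CC[C@@]2(C)O[Si]3(C(C)(C)C)C(C)(C)C | intermediate
25 | methyl 8α-acetoxy-1β,4α,6α-trihydroxyeudesm-11(13)-en-12-oate (CNP0272656.1) | C=C(C(=O)OC)[C@H]1[C@H](O)[C@@H]2[C@@](C)(C[C@@H]1OC(C)=O)[C@H](O)CC[C@@]2(C)O | target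

## Count and risks

Total steps: 15. Longest linear sequence: 15 steps (from geranyl acetate).

Steps most likely to fail:

1. Step 13 (Proposed new method). The silyl triflate may engage the aldehyde or the boronate before the epoxide, the β,γ-epoxy aldehyde may open to the hydroxy enal before it cyclises, or the allylboration may not follow in the same flask. Fallback: the event is divided into separate operations, each of a known type, setting out from 18. TBSOTf and 2,6-di-tert-butyl-4-methylpyridine at −78 °C should cyclise 18, with no aldehyde present, to the monocyclic triethylsilyl ether F1 (epoxide-initiated, oxygen-terminated cation–olefin cyclisation). PPTS in methanol should then give the monocyclic primary alcohol F2. Dess–Martin oxidation comes back to the route at 21, whose aldehyde now sits on a quaternary carbon and cannot eliminate. Sc(OTf)3-catalysed intramolecular allylboration at low temperature and hydrolysis then give 23.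

2. Step 6. Addition to the β,β-disubstituted enal may be slow, methyl transfer from zinc may compete, or face selectivity may be poor. Fallback: the carbinol centre is set by reduction instead, setting out from 8. Lithium methyl propiolate (LiHMDS, THF, −78 °C) should give the racemic propargylic alcohol F3, and MnO2 the cross-conjugated ynone F4. Corey–Bakshi–Shibata reduction with the (R)-methyl oxazaborolidine and catecholborane, the alkynyl group acting as the small substituent, comes back to the route at 10.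

3. Step 9. The dioxirane may be directed by the silanol to the C4=C5 olefin, or the face selectivity at C1=C10 may be poor. Fallback: oxygen delivery is made hydroxyl-directed, setting out from 14. PPTS in methanol should give the homoallylic alcohol F5. Vanadium/chiral bis-hydroxamic acid-catalysed epoxidation with cumene hydroperoxide, directed by the C8 hydroxyl and with the ligand antipode chosen for the (2R,3R)-oxirane, should give the epoxy alcohol F6. Negishi coupling of F6 with 17 as in step 10 comes back to the route at 19.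

## Further compounds

F1 | step 13 | monocyclic triethylsilyl ether: as 21 but with CH2CH2OSiEt3 on C10 in place of CH2CHO | CC[Si](CC)(CC)OCC[C@@]1(C)[C@H](O[Si](C)(C)C(C)(C)C)CC[C@@]2(C)O[Si](C(C)(C)C)(C(C)(C)C)O[C@@H](/C=C(\C(=O)OC)CB3OC(C)(C)C(C)(C)O3)[C@H]12
F2 | step 13 | monocyclic primary alcohol: as 21 but with CH2CH2OH on C10 in place of CH2CHO | OCC[C@@]1(C)[C@H](O[Si](C)(C)C(C)(C)C)CC[C@@]2(C)O[Si](C(C)(C)C)(C(C)(C)C)O[C@@H](/C=C(\C(=O)OC)CB3OC(C)(C)C(C)(C)O3)[C@H]12
F3 | step 6 | racemic methyl (5E,9E)-4-hydroxy-6,10-dimethyl-12-(triethylsilyloxy)dodeca-5,9-dien-2-ynoate | COC(=O)C#CC(O)/C=C(\C)CC/C=C(\C)CCO[Si](CC)(CC)CC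
F4 | step 6 | methyl (5E,9E)-6,10-dimethyl-4-oxo-12-(triethylsilyloxy)dodeca-5,9-dien-2-ynoate | COC(=O)C#CC(=O)/C=C(\C)CC/C=C(\C)CCO[Si](CC)(CC)CC
F5 | step 9 | methyl (2E,4R,5E,9E)-4-[(di-tert-butylhydroxysilyl)oxy]-12-hydroxy-2-iodo-6,10-dimethyldodeca-2,5,9-trienoate | COC(=O)/C(I)=C\[C@H](O[Si](O)(C(C)(C)C)C(C)(C)C)/C=C(\C)CC/C=C(\C)CCO
F6 | step 9 | methyl (2E,4R,5E)-4-[(di-tert-butylhydroxysilyl)oxy]-8-[(2R,3R)-3-(2-hydroxyethyl)-3-methyloxiran-2-yl]-2-iodo-6-methylocta-2,5-dienoate | COC(=O)/C(I)=C\[C@H](O[Si](O)(C(C)(C)C)C(C)(C)C)/C=C(\C)CC[C@H]1O[C@]1(C)CCO
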